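**Strategy.** Ring A is read as a quinone in disguise: its oxygens on C6 and C8a (O1) are para, those on C5 and C7 flank C6, and the acylated carbon C4a sits next to C8a. The C4–C4a bond is therefore made with reversed polarity, by light-driven addition of the acyl radical of a β-chlorocinnamaldehyde to C3 of symmetrical 2,6-dimethoxy-1,4-benzoquinone. This one operation joins the A and B halves, aromatises the quinone and sets all four A-ring oxygens in place without a regiochemical choice. The precursor pair is the quinone and a (Z)-3-aryl-3-chloropropenal, whose chloride later lets the pyranone close without an oxidant.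

Key step: step 3

Remark on the chemistry: the target has no stereocentre, so no enantiomer has to be controlled; the only stereo-elements on the way are Z-alkenes that disappear in step 4. The target is drawn as the free bis(hydrogen sulfate) and is delivered in that form by cold cation exchange of its salt.

**Step 1**
Reactants: 1 1-(3,4-dihydroxyphenyl)ethan-1-one
Product: 2 4-acetyl-1,2-phenylene bis(2,2-dimethylpropanoate)
Conditions: PivCl (2.4 equiv), Et3N, DMAP (cat.), CH2Cl2, 0 °C to rt
Reagents that add atoms: pivaloyl chloride CC(C)(C)C(=O)Cl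
Why: DMAP-catalysed O-acylation of both catechol hydroxyls; the hindered pivalates are chosen because they should survive POCl3, light, BBr3 and SO3 and still fall to methanolysis at the end.

**Step 2**
Reactants: 2 4-acetyl-1,2-phenylene bis(2,2-dimethylpropanoate)
Product: 3 4-[(1Z)-1-chloro-3-oxoprop-1-en-1-yl]-1,2-phenylene bis(2,2-dimethylpropanoate)
Conditions: POCl3 (3 equiv), DMF, 0 to 60 °C; then ice–water
Reagents that add atoms: phosphoryl chloride O=P(Cl)(Cl)Cl; N,N-dimethylformamide CN(C)C=O; water O
Why: Vilsmeier–Haack–Arnold chloroformylation of an aryl methyl ketone, in which the chloroiminium salt attacks the enol, the ketone oxygen is exchanged for chloride and hydrolysis frees the aldehyde, the Z isomer (aryl trans to CHO) being the favoured one; the acyloxy-deactivated ring should not be formylated.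

**Step 3**
Reactants: 3 4-[(1Z)-1-chloro-3-oxoprop-1-en-1-yl]-1,2-phenylene bis(2,2-dimethylpropanoate); 4 2,6-dimethoxy-1,4-benzoquinone
Product: 5 4-[(1Z)-1-chloro-3-(2,5-dihydroxy-4,6-dimethoxyphenyl)-3-oxoprop-1-en-1-yl]-1,2-phenylene bis(2,2-dimethylpropanoate)
Conditions: 4 (1.5 equiv), hν (405 nm LED), degassed MeCN/PhCF3, 0.05 M, 20 °C, Ar
Reagents that add atoms: none
Why: Photo-Friedel–Crafts acylation of a quinone: violet light excites only 4 (3 is transparent at 405 nm), its triplet abstracts the formyl hydrogen of 3, and the resulting nucleophilic σ-acyl radical bonds to C3 of the quinone (collapse of the semiquinone/acyl radical pair or chain addition to ground-state 4), after which the 2-acyl-ene-dione tautomerises to the hydroquinone, aromatisation being the driving force. The closest known reaction type is the light-induced acylation of 1,4-benzo- and naphthoquinones by aliphatic, aromatic and α,β-unsaturated aldehydes to acylhydroquinones. No ring is closed (the quinone ring becomes the aromatic A ring) and no stereocentre is formed; the Z-chloroalkene is carried over from 3 and its geometry is without consequence for step 4. The selectivity needed is C- over O-acylation at one defined ring carbon: C3 and C5 are the only unsubstituted positions of 4 and are equivalent through its mirror plane, and attack there gives a radical stabilised by the C2 methoxy and C1 carbonyl groups. Hydrogen abstraction should be favoured over [2+2] addition to the alkene because that alkene is electron-poor (chloro and acyloxyaryl substituents), and the product should be protected from further photochemistry by its hydrogen-bonded o-hydroxyaryl ketone. The polar alternative (acylium ion on the hydroquinone) would need a Lewis acid, which the reversed-polarity radical step avoids.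

**Step 4**
Reactants: 5 4-[(1Z)-1-chloro-3-(2,5-dihydroxy-4,6-dimethoxyphenyl)-3-oxoprop-1-en-1-yl]-1,2-phenylene bis(2,2-dimethylpropanoate)
Product: 6 4-(6-hydroxy-5,7-dimethoxy-4-oxo-4H-chromen-2-yl)-1,2-phenylene bis(2,2-dimethylpropanoate)
Conditions: K2CO3 (2.2 equiv), degassed acetone, rt, Ar
Reagents that add atoms: none
Why: Intramolecular vinylic substitution (oxa-Michael addition–elimination, 6-endo-trig closure of O1 onto C2, then loss of chloride), the reaction type by which o-hydroxyaryl β-chlorovinyl and β-aminovinyl ketones give chromones; only the hydroxyl ortho to the ketone can reach, so the C6 hydroxyl should stay free and no oxidant is needed.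

**Step 5**
Reactants: 6 4-(6-hydroxy-5,7-dimethoxy-4-oxo-4H-chromen-2-yl)-1,2-phenylene bis(2,2-dimethylpropanoate)
Product: 7 4-(5,6,7-trihydroxy-4-oxo-4H-chromen-2-yl)-1,2-phenylene bis(2,2-dimethylpropanoate)
Conditions: BBr3 (5 equiv), CH2Cl2, −78 to 0 °C; then ice–water, MeOH co-evaporation
Reagents that add atoms: none
Why: Lewis-acid cleavage of aryl methyl ethers with BBr3, in which the 5-OMe is activated by chelation to C4=O and the 7-OMe by the neighbouring C6–O–BBr2, while the aryl pivalates should resist because bromide cannot attack an aryl carbon and the tert-butyl group shields the carbonyl.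

**Step 6**
Reactants: 7 4-(5,6,7-trihydroxy-4-oxo-4H-chromen-2-yl)-1,2-phenylene bis(2,2-dimethylpropanoate)
Product: 8 bis(triethylammonium) 2-[3,4-bis(2,2-dimethylpropanoyloxy)phenyl]-5-hydroxy-4-oxo-4H-chromene-6,7-diyl bis(sulfate)
Conditions: SO3·NEt3 (8 equiv), Et3N, DMA, 60 °C, Ar; Sephadex LH-20
Reagents that add atoms: sulfur trioxide–triethylamine complex CC[N+](CC)(CC)S(=O)(=O)[O-]
Why: O-sulfation of phenols with an amine–SO3 complex should take the C6 and C7 hydroxyls, whereas the C5 hydroxyl is locked in the hydrogen-bonded chelate with C4=O and is the position that resists sulfation in 5-hydroxyflavones.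

**Step 7**
Reactants: 8 bis(triethylammonium) 2-[3,4-bis(2,2-dimethylpropanoyloxy)phenyl]-5-hydroxy-4-oxo-4H-chromene-6,7-diyl bis(sulfate)
Product: 10 6-hydroxyluteolin 6,7-bis(hydrogen sulfate) (target), via bis(triethylammonium) 6-hydroxyluteolin 6,7-disulfate 9 (not isolated)
Conditions: Et3N, DMAP (cat.), MeOH, 50 °C, Ar; evaporate; Dowex 50W-X8 (H+ form), H2O, 0 °C; freeze-dry
Reagents that add atoms: none
Why: DMAP-catalysed transesterification of the two aryl pivalates (phenoxide leaving groups, the second assisted by the freed neighbouring hydroxyl) under conditions to which aryl sulfate anions are inert, followed by cold cation exchange that replaces triethylammonium by protons.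

**Compound list**
1 | 1-(3,4-dihydroxyphenyl)ethan-1-one | CC(=O)c1ccc(O)c(O)c1 | starting material
2 | 4-acetyl-1,2-phenylene bis(2,2-dimethylpropanoate) | CC(=O)c1ccc(OC(=O)C(C)(C)C)c(OC(=O)C(C)(C)C)c1 | intermediate
3 | 4-[(1Z)-1-chloro-3-oxoprop-1-en-1-yl]-1,2-phenylene bis(2,2-dimethylpropanoate) | O=C/C=C(\Cl)c1ccc(OC(=O)C(C)(C)C)c(OC(=O)C(C)(C)C)c1 | intermediate
4 | 2,6-dimethoxy-1,4-benzoquinone | COC1=CC(=O)C=C(OC)C1=O | starting material
5 | 4-[(1Z)-1-chloro-3-(2,5-dihydroxy-4,6-dimethoxyphenyl)-3-oxoprop-1-en-1-yl]-1,2-phenylene bis(2,2-dimethylpropanoate) | COc1cc(O)c(C(=O)/C=C(\Cl)c2ccc(OC(=O)C(C)(C)C)c(OC(=O)C(C)(C)C)c2)c(OC)c1O | intermediate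
6 | 4-(6-hydroxy-5,7-dimethoxy-4-oxo-4H-chromen-2-yl)-1,2-phenylene bis(2,2-dimethylpropanoate) | COc1cc2oc(-c3ccc(OC(=O)C(C)(C)C)c(OC(=O)C(C)(C)C)c3)cc(=O)c2c(OC)c1O | intermediate
7 | 4-(5,6,7-trihydroxy-4-oxo-4H-chromen-2-yl)-1,2-phenylene bis(2,2-dimethylpropanoate) | O=c1cc(-c2ccc(OC(=O)C(C)(C)C)c(OC(=O)C(C)(C)C)c2)oc2cc(O)c(O)c(O)c12 | intermediate
8 | bis(triethylammonium) 2-[3,4-bis(2,2-dimethylpropanoyloxy)phenyl]-5-hydroxy-4-oxo-4H-chromene-6,7-diyl bis(sulfate) | O=c1cc(-c2ccc(OC(=O)C(C)(C)C)c(OC(=O)C(C)(C)C)c2)oc2cc(OS(=O)(=O)[O-])c(OS(=O)(=O)[O-])c(O)c12.CC[NH+](CC)CC.CC[NH+](CC)CC | intermediate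
9 | bis(triethylammonium) 2-(3,4-dihydroxyphenyl)-5-hydroxy-4-oxo-4H-chromene-6,7-diyl bis(sulfate) | O=c1cc(-c2ccc(O)c(O)c2)oc2cc(OS(=O)(=O)[O-])c(OS(=O)(=O)[O-])c(O)c12.CC[NH+](CC)CC.CC[NH+](CC)CC | intermediate
10 | 6-hydroxyluteolin 6,7-bis(hydrogen sulfate) | O=c1cc(-c2ccc(O)c(O)c2)oc2cc(OS(=O)(=O)O)c(OS(=O)(=O)O)c(O)c12 | target

**Total step count:** 7
**Longest linear sequence:** 7 steps (1 to 10; quinone 4 enters at step 3)

**Steps most likely to fail**

Step 3 (key step). The excited methoxyquinone may relax without hydrogen transfer or add to the alkene, or the radical pair may collapse at oxygen to a hydroquinone monoester, so that little C-acylated material forms. The fallback replaces the radical union by a polar, thermal one and sets out from 4. Reduction with Na2S2O4 should give 2,6-dimethoxyhydroquinone F1. Friedel–Crafts acetylation at its only free ring position (AcOH, BF3·OEt2) should give 1-(2,5-dihydroxy-4,6-dimethoxyphenyl)ethanone F2. Acid-mediated Claisen–Schmidt condensation (BF3·OEt2, which spares aryl esters) with 3,4-bis(pivaloyloxy)benzaldehyde F3, made from 3,4-dihydroxybenzaldehyde and pivaloyl chloride, should give the (E)-2',5'-dihydroxy-4',6'-dimethoxy-3,4-bis(pivaloyloxy)chalcone F4. Oxidative cyclisation with catalytic I2 in DMSO then brings the route back at 6.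

Step 6. Sulfation may stop at the monosulfate because the C6 hydroxyl is flanked on both sides and deactivated by the first sulfate anion. Forcing may begin to sulfate the chelated C5 hydroxyl, and the electron-rich triol may be oxidised by air in the basic medium. The fallback uses protected sulfate diesters and sets out from 7. 2,2,2-Trichloroethyl chlorosulfate (Et3N, DMAP, THF) should give the neutral, chromatographable bis(2,2,2-trichloroethyl sulfate) diester F5. Zn dust and HCO2NH4 in MeOH should remove both trichloroethyl groups by reductive fragmentation to give the bis(ammonium) disulfate still carrying the pivalates F6. Ammonia in MeOH should cleave the pivalates to bis(ammonium) 6-hydroxyluteolin 6,7-disulfate F7, and cold H+ exchange as in step 7 returns to the route at 10.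

Step 5. Acyl cleavage of one or both pivalates by the Lewis acid, or incomplete cleavage of the 7-OMe, would give mixtures that cannot be re-differentiated. The fallback uses hydrogenolysis-labile A-ring ethers so that no Lewis acid is needed, and sets out from 4 (with 3). Acid-catalysed alkoxy exchange of the vinylogous ester with benzyl alcohol (TsOH, toluene, removal of MeOH) should give 2,6-bis(benzyloxy)-1,4-benzoquinone F8. Photoacylation with 3 as in step 3 should give the 4',6'-bis(benzyloxy)-2',5'-dihydroxy-β-chlorochalcone F9. Closure as in step 4 should give the 5,7-bis(benzyloxy)-6-hydroxyflavone bis(pivalate) F10. Hydrogenolysis (H2, Pd/C, EtOAc) of the two benzyl ethers brings the route back at 7.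

**Further compounds**
F1 | step 3 | 2,6-dimethoxybenzene-1,4-diol | COc1cc(O)cc(OC)c1O
F2 | step 3 | 1-(2,5-dihydroxy-4,6-dimethoxyphenyl)ethan-1-one | CC(=O)c1c(O)cc(OC)c(O)c1OC
F3 | step 3 | 4-formyl-1,2-phenylene bis(2,2-dimethylpropanoate) | O=Cc1ccc(OC(=O)C(C)(C)C)c(OC(=O)C(C)(C)C)c1
F4 | step 3 | 4-[(1E)-3-(2,5-dihydroxy-4,6-dimethoxyphenyl)-3-oxoprop-1-en-1-yl]-1,2-phenylene bis(2,2-dimethylpropanoate) | COc1cc(O)c(C(=O)/C=C/c2ccc(OC(=O)C(C)(C)C)c(OC(=O)C(C)(C)C)c2)c(OC)c1O
F5 | step 6 | 4-{5-hydroxy-4-oxo-6,7-bis[(2,2,2-trichloroethoxy)sulfonyloxy]-4H-chromen-2-yl}-1,2-phenylene bis(2,2-dimethylpropanoate) | O=c1cc(-c2ccc(OC(=O)C(C)(C)C)c(OC(=O)C(C)(C)C)c2)oc2cc(OS(=O)(=O)OCC(Cl)(Cl)Cl)c(OS(=O)(=O)OCC(Cl)(Cl)Cl)c(O)c12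
F6 | step 6 | bis(ammonium) 2-[3,4-bis(2,2-dimethylpropanoyloxy)phenyl]-5-hydroxy-4-oxo-4H-chromene-6,7-diyl bis(sulfate) | O=c1cc(-c2ccc(OC(=O)C(C)(C)C)c(OC(=O)C(C)(C)C)c2)oc2cc(OS(=O)(=O)[O-])c(OS(=O)(=O)[O-])c(O)c12.[NH4+].[NH4+]
F7 | step 6 | bis(ammonium) 2-(3,4-dihydroxyphenyl)-5-hydroxy-4-oxo-4H-chromene-6,7-diyl bis(sulfate) | O=c1cc(-c2ccc(O)c(O)c2)oc2cc(OS(=O)(=O)[O-])c(OS(=O)(=O)[O-])c(O)c12.[NH4+].[NH4+]
F8 | step 5 | 2,6-bis(benzyloxy)-1,4-benzoquinone | O=C1C=C(OCc2ccccc2)C(=O)C(OCc2ccccc2)=C1
F9 | step 5 | 4-{(1Z)-3-[4,6-bis(benzyloxy)-2,5-dihydroxyphenyl]-1-chloro-3-oxoprop-1-en-1-yl}-1,2-phenylene bis(2,2-dimethylpropanoate) | O=C(/C=C(\Cl)c1ccc(OC(=O)C(C)(C)C)c(OC(=O)C(C)(C)C)c1)c1c(O)cc(OCc2ccccc2)c(O)c1OCc1ccccc1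
F10 | step 5 | 4-[5,7-bis(benzyloxy)-6-hydroxy-4-oxo-4H-chromen-2-yl]-1,2-phenylene bis(2,2-dimethylpropanoate) | O=c1cc(-c2ccc(OC(=O)C(C)(C)C)c(OC(=O)C(C)(C)C)c2)oc2cc(OCc3ccccc3)c(O)c(OCc3ccccc3)c12
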